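Cuts: the two depside C(=O)–O bonds (ring A acyl to O4 of ring B, ring B acyl to O4 of ring C), then, at the dihydro level of ring C, the bonds C1–C6 and C3–C4.
Enabling feature: ring C has CO2H on C1, oxygen on C2 and C4 and CH3 on C6, which is an acetoacetate (carboxyl, C1–C3) joined to a crotonate (C4–C6, methyl). In the 2,4-dioxocyclohexane form O4 is an unhindered vinylogous-acid oxygen and O2 sits in a β-keto ester beside C1, a difference the arene lacks.
Forward order: ring C is closed first and is the only ring built. Rings A and B are bought as arenes, protected and joined to an A–B acid chloride, which acylates O4 of the dione.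
Ring C is then aromatised by C1 selenenylation and selenoxide elimination, and one hydrogenolysis frees the acid and both phenols.
Stereochemistry: the target has none. C1 and C6 of ring C are stereogenic only in transit (racemic, trans by equilibration), matter only for the syn elimination, and are erased on aromatisation.

Key step: step 1

Assumption: the cyclohexanedione and its enol ester are drawn as keto tautomers although both are largely enolised in solution. Their reactivity is discussed for the enol or enolate forms.

Step 1
Reactants: 1 benzyl acetoacetate; 2 benzyl (E)-but-2-enoate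
Product: 4 benzyl trans-6-methyl-2,4-dioxocyclohexane-1-carboxylate (racemic), via Michael adduct 3 (not isolated)
Conditions: NaOCH2Ph (1.0 M in BnOH, 1.1 equiv), toluene, 90 °C; extraction of the sodium salt into H2O, then aq HCl, 0 °C
Reagents that add atoms: none
Why: This is a Michael–Dieckmann annulation: NaOCH2Ph deprotonates the doubly activated CH2 of 1, that carbon adds to the β-carbon of 2 (bond C1–C6) to give 3, and after proton transfer the enolate of the acetyl CH3 attacks the former crotonate ester carbonyl (bond C3–C4) and expels benzyloxide. The closest known reaction type is the alkoxide-mediated condensation of alkyl acetoacetates with alkyl crotonates to dihydro-orsellinates, here only moved to the benzyl series. Ring C closes in the 6-exo-trig mode, and every other enolate–carbonyl pairing within 3 would give a four-membered ring, so no competing cyclisation is expected. All stages up to the ring closure are reversible and the sequence is driven by deprotonation of the product to its vinylogous carboxylate salt, which also allows separation from benzyl alcohol by extraction into water before acidification. C1 and C6 arise racemic, with the trans relation fixed by equilibration of the acidic C1–H towards the diequatorial isomer, and neither centre survives step 11. The selectivity needed is C–C bond formation at the α-carbon before acylation at the methyl carbon, which the acidity order of the two sites secures, while the identity of both ester alkoxy groups with the base rules out ester scrambling.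

Step 2
Reactants: 5 methyl 2,4-dihydroxy-6-methylbenzoate (methyl orsellinate)
Product: 6 methyl 4-(benzyloxy)-2-hydroxy-6-methylbenzoate
Conditions: BnBr (1.05 equiv), K2CO3, acetone, reflux
Reagents that add atoms: benzyl bromide, BrCc1ccccc1
Why: Williamson ether synthesis under weak base: the C4 hydroxyl is free and the more acidic one, whereas the C2 hydroxyl is hydrogen-bonded to the ester carbonyl, so one equivalent of BnBr should alkylate O4 only.

Step 3
Reactants: 6 methyl 4-(benzyloxy)-2-hydroxy-6-methylbenzoate
Product: 7 methyl 4-(benzyloxy)-2-methoxy-6-methylbenzoate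
Conditions: MeI (excess), K2CO3, DMF, 50 °C
Reagents that add atoms: iodomethane, CI
Why: Williamson O-methylation of the remaining chelated phenol, which should react once excess MeI, a dipolar solvent and gentle heating are used, no other acidic site being present.

Step 4
Reactants: 7 methyl 4-(benzyloxy)-2-methoxy-6-methylbenzoate
Product: 8 4-(benzyloxy)-2-methoxy-6-methylbenzoic acid (ring A acid)
Conditions: KOH, DMSO–H2O, 100 °C; then aq HCl
Reagents that add atoms: potassium hydroxide, [K+].[OH-] (source of the carboxyl OH oxygen)
Why: Saponification of a di-ortho-substituted benzoate, slow under ordinary conditions but feasible with poorly solvated hydroxide in hot aqueous DMSO, to which the benzyl and methyl aryl ethers are inert.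

Step 5
Reactants: 8 4-(benzyloxy)-2-methoxy-6-methylbenzoic acid; 9 2,4-dihydroxy-6-methylbenzaldehyde
Product: 11 4-formyl-3-hydroxy-5-methylphenyl 4-(benzyloxy)-2-methoxy-6-methylbenzoate, via mixed trifluoroacetic anhydride 10 (not isolated)
Conditions: (CF3CO)2O, toluene, 0 °C to rt
Reagents that add atoms: trifluoroacetic anhydride, O=C(OC(=O)C(F)(F)F)C(F)(F)F (its trifluoroacetoxy unit is carried only by intermediate 10 and nothing of it stays in 11)
Why: Depside esterification through a mixed trifluoroacetic anhydride, whose acylium-like character overcomes the two ortho substituents of 8, and of the two hydroxyls of 9 only the one at C4 should react because the C2 hydroxyl is chelated to the formyl group.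

Step 6
Reactants: 11 4-formyl-3-hydroxy-5-methylphenyl 4-(benzyloxy)-2-methoxy-6-methylbenzoate
Product: 12 3-(benzyloxy)-4-formyl-5-methylphenyl 4-(benzyloxy)-2-methoxy-6-methylbenzoate
Conditions: BnBr, K2CO3, DMF, 40 °C
Reagents that add atoms: benzyl bromide, BrCc1ccccc1
Why: Williamson benzylation of the chelated ortho-hydroxy aldehyde, in which the hindered aryl ester link withstands anhydrous carbonate and the masking keeps this oxygen out of steps 8 and 9.

Step 7
Reactants: 12 3-(benzyloxy)-4-formyl-5-methylphenyl 4-(benzyloxy)-2-methoxy-6-methylbenzoate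
Product: 13 2-(benzyloxy)-4-{[4-(benzyloxy)-2-methoxy-6-methylbenzoyl]oxy}-6-methylbenzoic acid (A–B acid; its acyl residue is called A–B aroyl below)
Conditions: NaClO2, NaH2PO4, 2-methyl-2-butene, t-BuOH–THF–H2O, rt
Reagents that add atoms: sodium chlorite, [Na+].[O-]Cl=O
Why: Pinnick oxidation turns the aldehyde into the acid near neutral pH without touching the aryl ester or the benzyl ethers, the alkene scavenging HOCl that could otherwise chlorinate the electron-rich rings.

Step 8
Reactants: 13 A–B acid
Product: 14 2-(benzyloxy)-4-{[4-(benzyloxy)-2-methoxy-6-methylbenzoyl]oxy}-6-methylbenzoyl chloride (A–B acid chloride)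
Conditions: (COCl)2, DMF (cat.), CH2Cl2, 0 °C to rt; evaporation, used crude
Reagents that add atoms: oxalyl chloride, O=C(Cl)C(=O)Cl
Why: Acid chloride formation through the Vilsmeier-type chloroiminium salt from (COCl)2 and DMF, mild enough for the aryl ester and benzyl ethers since every phenol is masked.

Step 9
Reactants: 14 A–B acid chloride; 4 benzyl trans-6-methyl-2,4-dioxocyclohexane-1-carboxylate
Product: 15 benzyl trans-4-(A–B aroyloxy)-6-methyl-2-oxocyclohex-3-ene-1-carboxylate (racemic)
Conditions: Et3N (1.1 equiv), CH2Cl2, 0 °C to rt
Reagents that add atoms: none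
Why: O-acylation of a cyclic 1,3-dione to its enol ester: Et3N ionises only the vinylogous acid (O2–C2–C3–C4–O4), the di-ortho-substituted acyl chloride should take the oxygen flanked by CH2 groups (O4) instead of O2 next to the ester-bearing C1, and the absence of cyanide or DMAP-type acyl-transfer catalysts holds back migration of the acyl group to C3.

Step 10
Reactants: 15 benzyl trans-4-(A–B aroyloxy)-6-methyl-2-oxocyclohex-3-ene-1-carboxylate
Product: 16 benzyl 4-(A–B aroyloxy)-6-methyl-2-oxo-1-(phenylselanyl)cyclohex-3-ene-1-carboxylate, SePh trans to the C6 methyl and cis to H6 (racemic)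
Conditions: PhSeCl, pyridine, CH2Cl2, 0 °C
Reagents that add atoms: benzeneselenenyl chloride, Cl[Se]c1ccccc1
Why: Electrophilic α-selenenylation of a β-keto ester through its enol: with C3 now deactivated as part of an acyloxy enone, C1 is the only nucleophilic carbon, and PhSe should enter anti to the pseudoaxial C6 methyl group, which sets the new quaternary centre C1 with selenium cis to H6 as the later syn elimination demands.

Step 11
Reactants: 16 C1 selenide
Product: 19 benzyl 4-(A–B aroyloxy)-2-hydroxy-6-methylbenzoate (tribenzyl-protected tridepside), via selenoxide 17 (not isolated), via cyclohexadienone 18 (not isolated)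
Conditions: mCPBA (1.0 equiv), CH2Cl2, −78 °C to rt; chromatography on SiO2
Reagents that add atoms: 3-chloroperbenzoic acid, OOC(=O)c1cccc(Cl)c1 (its oxygen sits on selenium in 17 and leaves with the selenium)
Why: Selenoxide syn elimination: chemoselective oxidation at selenium gives 17, which loses PhSeOH through a five-membered cyclic transition state involving the cis H6 (the only β-hydrogen), and the cross-conjugated dienone 18 with its C5 methylene tautomerises at once to the phenol, erasing C1 and C6 as stereocentres and exposing the C2 hydroxyl.

Step 12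
Reactants: 19 tribenzyl-protected tridepside
Product: 20 umbilicaric acid
Conditions: H2 (1 atm), 10% Pd/C, EtOAc, rt
Reagents that add atoms: none
Why: Catalytic hydrogenolysis cleaves the benzyl ester and both benzyl aryl ethers in one operation under neutral conditions that leave the two depside esters and the methyl ether intact.

Compound list
1 | benzyl acetoacetate | CC(=O)CC(=O)OCc1ccccc1 | starting material
2 | benzyl (E)-but-2-enoate | C/C=C/C(=O)OCc1ccccc1 | starting material
3 | dibenzyl 2-acetyl-3-methylpentanedioate (Michael adduct, racemic mixture of diastereomers, not isolated) | CC(=O)C(C(=O)OCc1ccccc1)C(C)CC(=O)OCc1ccccc1 | intermediate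
4 | benzyl trans-6-methyl-2,4-dioxocyclohexane-1-carboxylate (racemic, one enantiomer drawn) | C[C@@H]1CC(=O)CC(=O)[C@H]1C(=O)OCc1ccccc1 | intermediate
5 | methyl 2,4-dihydroxy-6-methylbenzoate | COC(=O)c1c(C)cc(O)cc1O | starting material
6 | methyl 4-(benzyloxy)-2-hydroxy-6-methylbenzoate | COC(=O)c1c(C)cc(OCc2ccccc2)cc1O | intermediate
7 | methyl 4-(benzyloxy)-2-methoxy-6-methylbenzoate | COC(=O)c1c(C)cc(OCc2ccccc2)cc1OC | intermediate
8 | 4-(benzyloxy)-2-methoxy-6-methylbenzoic acid | COc1cc(OCc2ccccc2)cc(C)c1C(=O)O | intermediate
9 | 2,4-dihydroxy-6-methylbenzaldehyde | Cc1cc(O)cc(O)c1C=O | starting material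
10 | 4-(benzyloxy)-2-methoxy-6-methylbenzoic trifluoroacetic anhydride (not isolated) | COc1cc(OCc2ccccc2)cc(C)c1C(=O)OC(=O)C(F)(F)F | intermediate
11 | 4-formyl-3-hydroxy-5-methylphenyl 4-(benzyloxy)-2-methoxy-6-methylbenzoate | COc1cc(OCc2ccccc2)cc(C)c1C(=O)Oc1cc(C)c(C=O)c(O)c1 | intermediate
12 | 3-(benzyloxy)-4-formyl-5-methylphenyl 4-(benzyloxy)-2-methoxy-6-methylbenzoate | COc1cc(OCc2ccccc2)cc(C)c1C(=O)Oc1cc(C)c(C=O)c(OCc2ccccc2)c1 | intermediate
13 | 2-(benzyloxy)-4-{[4-(benzyloxy)-2-methoxy-6-methylbenzoyl]oxy}-6-methylbenzoic acid | COc1cc(OCc2ccccc2)cc(C)c1C(=O)Oc1cc(C)c(C(=O)O)c(OCc2ccccc2)c1 | intermediate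
14 | 2-(benzyloxy)-4-{[4-(benzyloxy)-2-methoxy-6-methylbenzoyl]oxy}-6-methylbenzoyl chloride | COc1cc(OCc2ccccc2)cc(C)c1C(=O)Oc1cc(C)c(C(=O)Cl)c(OCc2ccccc2)c1 | intermediate
15 | benzyl trans-4-(A–B aroyloxy)-6-methyl-2-oxocyclohex-3-ene-1-carboxylate (racemic, one enantiomer drawn) | C[C@@H]1CC(OC(=O)c2c(C)cc(OC(=O)c3c(C)cc(OCc4ccccc4)cc3OC)cc2OCc2ccccc2)=CC(=O)[C@H]1C(=O)OCc1ccccc1 | intermediate
16 | benzyl 4-(A–B aroyloxy)-6-methyl-2-oxo-1-(phenylselanyl)cyclohex-3-ene-1-carboxylate, SePh trans to CH3 (racemic, one enantiomer drawn) | C[C@@H]1CC(OC(=O)c2c(C)cc(OC(=O)c3c(C)cc(OCc4ccccc4)cc3OC)cc2OCc2ccccc2)=CC(=O)[C@]1([Se]c1ccccc1)C(=O)OCc1ccccc1 | intermediate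
17 | selenoxide of 16 (configuration at selenium undefined, not isolated) | C[C@@H]1CC(OC(=O)c2c(C)cc(OC(=O)c3c(C)cc(OCc4ccccc4)cc3OC)cc2OCc2ccccc2)=CC(=O)[C@]1([Se](=O)c1ccccc1)C(=O)OCc1ccccc1 | intermediate
18 | benzyl 4-(A–B aroyloxy)-2-methyl-6-oxocyclohexa-1,4-diene-1-carboxylate (cross-conjugated dienone, not isolated) | CC1=C(C(=O)OCc2ccccc2)C(=O)C=C(OC(=O)c2c(C)cc(OC(=O)c3c(C)cc(OCc4ccccc4)cc3OC)cc2OCc2ccccc2)C1 | intermediate
19 | benzyl 4-({2-(benzyloxy)-4-[(4-(benzyloxy)-2-methoxy-6-methylbenzoyl)oxy]-6-methylbenzoyl}oxy)-2-hydroxy-6-methylbenzoate | COc1cc(OCc2ccccc2)cc(C)c1C(=O)Oc1cc(C)c(C(=O)Oc2cc(C)c(C(=O)OCc3ccccc3)c(O)c2)c(OCc2ccccc2)c1 | intermediate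
20 | umbilicaric acid | COc1cc(O)cc(C)c1C(=O)Oc1cc(C)c(C(=O)Oc2cc(C)c(C(=O)O)c(O)c2)c(O)c1 | target

Total step count: 12.
Longest linear sequence: 11 steps (steps 2–12, from 5). The ring C branch runs through steps 1 and 9–12.

Steps most likely to fail

Step 9 (enol acylation).
- What may go wrong: acyl transfer from the di-ortho-substituted chloride may be slow, the acyl group may spread over O4 and O2, or it may drift from oxygen to C3.
- Fallback: the oxygen differentiation is moved from the dione to the arene. Setting out from 4, bromination–dehydrobromination (Br2, 1 equiv, DMF, 0 to 80 °C) should aromatise ring C to benzyl 2,4-dihydroxy-6-methylbenzoate F1. Acid 13 is then activated with (CF3CO)2O in toluene as its mixed trifluoroacetic anhydride F2. This should esterify the free C4 hydroxyl of F1 while the C2 hydroxyl stays chelated to the benzyl ester.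
- Return: the fallback comes back to the route at 19 and bypasses steps 8–11.

Step 10 (selenenylation).
- What may go wrong: the enol ester is a vinylogous anhydride, so pyridine and chloride may strip off the aroyl group. Transfer of selenium to C1 may also be reversible and incomplete.
- Fallback: a selenium-free dehydrogenation by hydride abstraction. Setting out from 15, DDQ in toluene or dioxane (rt to 60 °C) should act on the chelated dienol tautomer. That tautomer is a cyclohexa-1,3-diene with C5 and C6 as its only sp3 carbons, and after loss of hydride and a proton it is the arene. Simple benzyl ethers are oxidised far more slowly.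
- Return: the fallback comes back at 19, and no compound outside the list is made (F0).

Step 11 (oxidation and elimination).
- What may go wrong: poor facial selectivity in step 10 would surface here, because material with selenium cis to the C6 methyl has no syn hydrogen to lose. Re-addition of the selenenic acid, selenenylation of the fresh phenol, or attack of the peracid on the enol ester could also erode the step.
- Fallback: a Saegusa–Ito dehydrogenation. Setting out from 15, TMSOTf and Et3N in CH2Cl2 at 0 °C should give benzyl 4-(A–B aroyloxy)-6-methyl-2-[(trimethylsilyl)oxy]cyclohexa-1,3-diene-1-carboxylate F3. Pd(OAc)2 in MeCN at rt should then convert F3 into a palladium enolate at C1. This enolate can change faces through its oxygen-bound form, so syn β-hydride elimination towards H6 stays reachable.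
- Return: the resulting dienone 18 tautomerises and the fallback comes back at 19.

Further compounds
F1 | step 9 | benzyl 2,4-dihydroxy-6-methylbenzoate | Cc1cc(O)cc(O)c1C(=O)OCc1ccccc1
F2 | step 9 | 2-(benzyloxy)-4-{[4-(benzyloxy)-2-methoxy-6-methylbenzoyl]oxy}-6-methylbenzoic trifluoroacetic anhydride | COc1cc(OCc2ccccc2)cc(C)c1C(=O)Oc1cc(C)c(C(=O)OC(=O)C(F)(F)F)c(OCc2ccccc2)c1
F0 | step 10 | none | none
F3 | step 11 | benzyl 4-(A–B aroyloxy)-6-methyl-2-[(trimethylsilyl)oxy]cyclohexa-1,3-diene-1-carboxylate (racemic, one enantiomer drawn) | C[C@@H]1CC(OC(=O)c2c(C)cc(OC(=O)c3c(C)cc(OCc4ccccc4)cc3OC)cc2OCc2ccccc2)=CC(O[Si](C)(C)C)=C1C(=O)OCc1ccccc1
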